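## Retrosynthetic overview

1. The lactone C5–O bond, the only ring of the target, is made last: the ester carbonyl closes onto the allylic carbon of trans-vinyl epoxide 16 with inversion, which sets C5 (R) and frees the C4 hydroxyl.
2. Epoxide 16 (both stereocentres, E-alkylidene) comes from Morita–Baylis–Hillman (MBH) carbonate 12 and prenal 13 through a chiral sulfonium allylide generated by sulfide catalysis (new step).
3. Carbonate 12 comes from aldehyde 9 by MBH reaction with methyl acrylate and Boc activation.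
4. Aldehyde 9 comes from nerol 1: esterification with acid 2, SeO2 oxidation of the terminal (E)-methyl, bromide formation, C2 homologation with an acetaldehyde azaenolate.
5. Ring order: oxirane (step 7), then γ-lactone (step 8) at the oxirane's expense.

Assumption: (2E)-3-methylpent-2-enoic acid is bought as the pure E acid; the catalyst (2R,5R)-2,5-dimethylthiolane is bought or made from (2S,5S)-hexane-2,5-diol and is not counted as a route compound.

## Route

Step 1
Reactants: 1 nerol; 2 (2E)-3-methylpent-2-enoic acid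
Product: 3 (2Z)-3,7-dimethylocta-2,6-dien-1-yl (2E)-3-methylpent-2-enoate
Conditions: DCC (1.1 equiv), DMAP (0.1 equiv), CH2Cl2, 0 °C → rt
Reagents that add atoms: none
Why: Steglich esterification joins the primary allylic alcohol and the enoic acid under neutral conditions, so neither the Z-alkene of nerol nor the E-enoate is isomerised.

Step 2
Reactants: 3 (2Z)-3,7-dimethylocta-2,6-dien-1-yl (2E)-3-methylpent-2-enoate
Product: 4 (2Z,6E)-8-hydroxy-3,7-dimethylocta-2,6-dien-1-yl (2E)-3-methylpent-2-enoate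
Conditions: SeO2 (0.5 equiv), salicylic acid (0.1 equiv), t-BuOOH (70% aq, 3 equiv), CH2Cl2, rt
Reagents that add atoms: selenium dioxide, O=[Se]=O (oxygen donor); tert-butyl hydroperoxide, CC(C)(C)OO (terminal oxidant that restores SeO2)
Why: Catalytic Riley allylic oxidation (ene reaction then [2,3]-shift) attacks the most electron-rich terminal trisubstituted alkene at its (E)-methyl group, giving the 6E allylic alcohol, while the ester-deactivated 2,3-alkene and the enoate do not react.

Step 3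
Reactants: 4 (2Z,6E)-8-hydroxy-3,7-dimethylocta-2,6-dien-1-yl (2E)-3-methylpent-2-enoate
Product: 5 (2Z,6E)-8-bromo-3,7-dimethylocta-2,6-dien-1-yl (2E)-3-methylpent-2-enoate
Conditions: CBr4 (1.2 equiv), PPh3 (1.25 equiv), CH2Cl2, −20 → 0 °C
Reagents that add atoms: tetrabromomethane, BrC(Br)(Br)Br
Why: Appel bromination displaces the primary allylic oxyphosphonium by SN2 without allylic shift or E/Z change, and the esters are inert.

Step 4
Reactants: 5 (2Z,6E)-8-bromo-3,7-dimethylocta-2,6-dien-1-yl (2E)-3-methylpent-2-enoate; 6 N-tert-butylethanimine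
Product: 9 (2Z,6E)-3,7-dimethyl-10-oxodeca-2,6-dien-1-yl (2E)-3-methylpent-2-enoate, via lithium azaenolate 7 (not isolated), via N-tert-butyl aldimine 8 (not isolated)
Conditions: 6 (1.1 equiv), LDA (1.1 equiv), THF, −78 → 0 °C; then 5, −78 → −40 °C; then aq. tartaric acid (pH 4), 0 °C → rt
Reagents that add atoms: water, O (aldehyde oxygen on hydrolysis of imine 8)
Why: Metalloenamine (azaenolate) alkylation gives clean SN2 at the primary allylic bromide at −78 °C, faster than attack on the hindered conjugated ester, and mild hydrolysis of the imine releases the two-carbon-extended aldehyde with the 6E alkene intact.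

Step 5
Reactants: 9 (2Z,6E)-3,7-dimethyl-10-oxodeca-2,6-dien-1-yl (2E)-3-methylpent-2-enoate; 10 methyl acrylate
Product: 11 methyl (6E,10Z)-3-hydroxy-6,10-dimethyl-2-methylidene-12-{[(2E)-3-methylpent-2-enoyl]oxy}dodeca-6,10-dienoate (racemic)
Conditions: 10 (3 equiv), DABCO (1.0 equiv), 1,4-dioxane/H2O 1:1, rt, 36–48 h
Reagents that add atoms: none
Why: Morita–Baylis–Hillman reaction of an unbranched aliphatic aldehyde with methyl acrylate; the β,β-disubstituted enoate in the chain is not an acceptor, and the racemic carbinol centre is erased in step 7.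

Step 6
Reactants: 11 methyl (6E,10Z)-3-hydroxy-6,10-dimethyl-2-methylidene-12-{[(2E)-3-methylpent-2-enoyl]oxy}dodeca-6,10-dienoate
Product: 12 methyl (6E,10Z)-3-[(tert-butoxycarbonyl)oxy]-6,10-dimethyl-2-methylidene-12-{[(2E)-3-methylpent-2-enoyl]oxy}dodeca-6,10-dienoate (racemic)
Conditions: Boc2O (1.3 equiv), DMAP (0.1 equiv), CH2Cl2, 0 °C → rt
Reagents that add atoms: di-tert-butyl dicarbonate, CC(C)(C)OC(=O)OC(=O)OC(C)(C)C
Why: DMAP-catalysed O-acylation gives the standard MBH tert-butyl carbonate, whose leaving group later supplies its own base.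

Step 7
Reactants: 12 methyl (6E,10Z)-3-[(tert-butoxycarbonyl)oxy]-6,10-dimethyl-2-methylidene-12-{[(2E)-3-methylpent-2-enoyl]oxy}dodeca-6,10-dienoate; 13 3-methylbut-2-enal
Product: 16 methyl (2E,6E,10Z)-6,10-dimethyl-12-{[(2E)-3-methylpent-2-enoyl]oxy}-2-[(2S,3S)-3-(2-methylprop-1-en-1-yl)oxiran-2-yl]dodeca-2,6,10-trienoate, via allylsulfonium tert-butyl carbonate 14 (not isolated), via sulfonium ylide 15 (not isolated)
Conditions: (2R,5R)-2,5-dimethylthiolane (20 mol %), 13 (3 equiv), 4 Å MS, MeCN, 40 °C, slow addition of 12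
Reagents that add atoms: none
Why: Proposed new method: the sulfide adds SN2′ to the acrylate CH2 of 12 and expels tert-butyl carbonate, which collapses to CO2 and one equivalent of tert-butoxide that deprotonates sulfonium 14 to the 2-(methoxycarbonyl)allyl ylide 15; 15 adds through its α-carbon to the prenal C=O (anti betaine) and closes 3-exo-tet to the trans-epoxide with release of the sulfide, the C2-symmetric (2R,5R)-thiolane fixing the ylide face (S at the ylide carbon) and the anti betaine fixing S at the aldehyde carbon, by analogy with the (S,S) sense I recall for this sulfide in benzylidene transfer (to be confirmed on this ylide; the (2S,5S) sulfide is equally accessible); the closest known reaction types are chiral-sulfide ylide epoxidation from allyl halides plus external base (Corey–Chaykovsky type) and phosphine- or amine-catalysed ylide generation from MBH carbonates.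

Step 8
Reactants: 16 methyl (2E,6E,10Z)-6,10-dimethyl-12-{[(2E)-3-methylpent-2-enoyl]oxy}-2-[(2S,3S)-3-(2-methylprop-1-en-1-yl)oxiran-2-yl]dodeca-2,6,10-trienoate
Product: 18 (2Z,6E,10E)-10-[(4S,5R)-4-hydroxy-5-(2-methylprop-1-en-1-yl)-2-oxooxolan-3-ylidene]-3,7-dimethyldeca-2,6-dien-1-yl (2E)-3-methylpent-2-enoate, via lactonium tosylate 17 (not isolated)
Conditions: PPTS (10 mol %), MeCN/H2O 20:1, 0 °C → rt
Reagents that add atoms: water, O (taken up when lactonium 17 loses methanol)
Why: Acid-catalysed epoxy-ester lactonisation by neighbouring-group participation: the geminal ester carbonyl oxygen opens the protonated vinyl epoxide at its allylic, cation-stabilised carbon in the only unstrained ring size (five), with inversion there and retention at the carbinol carbon, so the (2S,3S)-trans-epoxide gives the (4S,5R)-trans-lactone, and PPTS leaves the trisubstituted alkenes and the neryl ester alone.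

## Compound list

1 | nerol [(2Z)-3,7-dimethylocta-2,6-dien-1-ol] | OC/C=C(/C)CCC=C(C)C | starting material
2 | (2E)-3-methylpent-2-enoic acid | CC/C(C)=C/C(=O)O | starting material
3 | (2Z)-3,7-dimethylocta-2,6-dien-1-yl (2E)-3-methylpent-2-enoate | CC/C(C)=C/C(=O)OC/C=C(/C)CCC=C(C)C | intermediate
4 | (2Z,6E)-8-hydroxy-3,7-dimethylocta-2,6-dien-1-yl (2E)-3-methylpent-2-enoate | CC/C(C)=C/C(=O)OC/C=C(/C)CC/C=C(\C)CO | intermediate
5 | (2Z,6E)-8-bromo-3,7-dimethylocta-2,6-dien-1-yl (2E)-3-methylpent-2-enoate | CC/C(C)=C/C(=O)OC/C=C(/C)CC/C=C(\C)CBr | intermediate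
6 | N-tert-butylethanimine (acetaldehyde N-tert-butylimine) | C/C=N/C(C)(C)C | starting material
7 | lithium azaenolate of 6 (lithium N-tert-butylethenylamide) | C=CN([Li])C(C)(C)C | intermediate (not isolated)
8 | N-tert-butyl aldimine of 9 | CC/C(C)=C/C(=O)OC/C=C(/C)CC/C=C(\C)CC/C=N/C(C)(C)C | intermediate (not isolated)
9 | (2Z,6E)-3,7-dimethyl-10-oxodeca-2,6-dien-1-yl (2E)-3-methylpent-2-enoate | CC/C(C)=C/C(=O)OC/C=C(/C)CC/C=C(\C)CCC=O | intermediate
10 | methyl acrylate | C=CC(=O)OC | starting material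
11 | methyl (6E,10Z)-3-hydroxy-6,10-dimethyl-2-methylidene-12-{[(2E)-3-methylpent-2-enoyl]oxy}dodeca-6,10-dienoate (racemic) | CC/C(C)=C/C(=O)OC/C=C(/C)CC/C=C(\C)CCC(O)C(=C)C(=O)OC | intermediate
12 | methyl (6E,10Z)-3-[(tert-butoxycarbonyl)oxy]-6,10-dimethyl-2-methylidene-12-{[(2E)-3-methylpent-2-enoyl]oxy}dodeca-6,10-dienoate (racemic) | CC/C(C)=C/C(=O)OC/C=C(/C)CC/C=C(\C)CCC(OC(=O)OC(C)(C)C)C(=C)C(=O)OC | intermediate
13 | 3-methylbut-2-enal (prenal) | CC(C)=CC=O | starting material
14 | (2R,5R)-1-[(2Z,6E,10Z)-2-(methoxycarbonyl)-6,10-dimethyl-12-{[(2E)-3-methylpent-2-enoyl]oxy}dodeca-2,6,10-trien-1-yl]-2,5-dimethylthiolan-1-ium tert-butyl carbonate | CC/C(C)=C/C(=O)OC/C=C(/C)CC/C=C(\C)CC/C=C(/C(=O)OC)C[S+]1[C@H](C)CC[C@H]1C.CC(C)(C)OC(=O)[O-] | intermediate (not isolated)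
15 | sulfonium ylide derived from 14 | CC/C(C)=C/C(=O)OC/C=C(/C)CC/C=C(\C)CC/C=C(/C(=O)OC)[CH-][S+]1[C@H](C)CC[C@H]1C | intermediate (not isolated)
16 | methyl (2E,6E,10Z)-6,10-dimethyl-12-{[(2E)-3-methylpent-2-enoyl]oxy}-2-[(2S,3S)-3-(2-methylprop-1-en-1-yl)oxiran-2-yl]dodeca-2,6,10-trienoate | CC/C(C)=C/C(=O)OC/C=C(/C)CC/C=C(\C)CC/C=C(/C(=O)OC)[C@@H]1O[C@H]1C=C(C)C | intermediate
17 | (4S,5R)-4-hydroxy-2-methoxy-5-(2-methylprop-1-en-1-yl)-3-ylidene-4,5-dihydro-3H-furan-2-ylium (lactonium) tosylate carrying the full side chain | CC/C(C)=C/C(=O)OC/C=C(/C)CC/C=C(\C)CC/C=C1/[C+](OC)O[C@H](C=C(C)C)[C@H]1O.Cc1ccc(cc1)S(=O)(=O)[O-] | intermediate (not isolated)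
18 | (2Z,6E,10E)-10-[(4S,5R)-4-hydroxy-5-(2-methylprop-1-en-1-yl)-2-oxooxolan-3-ylidene]-3,7-dimethyldeca-2,6-dien-1-yl (2E)-3-methylpent-2-enoate | CC/C(C)=C/C(=O)OC/C=C(/C)CC/C=C(\C)CC/C=C1/C(=O)O[C@H](C=C(C)C)[C@H]1O | target

## Step count and risks

Total steps: 8. Longest linear sequence: 8 (1 → 18). Crude 16 is acid-labile on silica and can be carried straight into step 8.

**Step 7 (proposed new method).** Risks: the dialkyl sulfide may add too slowly to the carbonate; the ylide may attack a second molecule of 12 or react through its γ-carbon; the trans/cis ratio, the ee and the alkylidene geometry set in 14 are untested for this ylide. Fallback from 11, rejoining at 16: PBr3 in Et2O at 0 °C converts 11 with allylic transposition into methyl (2Z,6E,10Z)-2-(bromomethyl)-6,10-dimethyl-12-{[(2E)-3-methylpent-2-enoyl]oxy}dodeca-2,6,10-trienoate F1. F1 alkylates stoichiometric (2R,5R)-2,5-dimethylthiolane in acetone at rt to give (2R,5R)-1-[(2Z,6E,10Z)-2-(methoxycarbonyl)-6,10-dimethyl-12-{[(2E)-3-methylpent-2-enoyl]oxy}dodeca-2,6,10-trien-1-yl]-2,5-dimethylthiolan-1-ium bromide F2. F2 with 13 and Cs2CO3 in MeCN at 0 °C gives 16. This is the established halide-plus-base sulfonium-ylide epoxidation, with a preformed salt of defined alkene geometry and a non-hydrolytic base.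

**Step 8.** Risks: the methyl ester carbonyl may be too weak a neighbouring group, so water could add SN2′ at the tertiary allyl terminus or the epoxide could rearrange to a ketone; SN1 character could erode the trans relationship. Fallback from 9, rejoining at 18: steps 5–7 (or the step 7 fallback) are run with tert-butyl acrylate in place of 10. This gives tert-butyl (6E,10Z)-3-hydroxy-6,10-dimethyl-2-methylidene-12-{[(2E)-3-methylpent-2-enoyl]oxy}dodeca-6,10-dienoate F3, then its carbonate tert-butyl (6E,10Z)-3-[(tert-butoxycarbonyl)oxy]-6,10-dimethyl-2-methylidene-12-{[(2E)-3-methylpent-2-enoyl]oxy}dodeca-6,10-dienoate F4, then tert-butyl (2E,6E,10Z)-6,10-dimethyl-12-{[(2E)-3-methylpent-2-enoyl]oxy}-2-[(2S,3S)-3-(2-methylprop-1-en-1-yl)oxiran-2-yl]dodeca-2,6,10-trienoate F5. With CSA (5 mol %) in dry CH2Cl2 at 0 °C the tert-butyl ester closes onto the epoxide and loses 2-methylpropene, giving 18 without water present.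

**Step 4.** Risk: the azaenolate may deprotonate or attack the enoate ester instead of displacing the bromide. Fallback from 5, rejoining at 9: Suzuki coupling of 5 with (E)-2-(2-ethoxyvinyl)-4,4,5,5-tetramethyl-1,3,2-dioxaborolane [Pd(PPh3)4, K3PO4, THF/H2O, 50 °C] gives the enol ether (2Z,6E,9E)-10-ethoxy-3,7-dimethyldeca-2,6,9-trien-1-yl (2E)-3-methylpent-2-enoate F6. 1 M HCl in THF at 0 °C then unmasks aldehyde 9, so no strong base meets the ester.

Further compounds
F1 | step 7 | methyl (2Z,6E,10Z)-2-(bromomethyl)-6,10-dimethyl-12-{[(2E)-3-methylpent-2-enoyl]oxy}dodeca-2,6,10-trienoate | CC/C(C)=C/C(=O)OC/C=C(/C)CC/C=C(\C)CC/C=C(/C(=O)OC)CBr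
F2 | step 7 | (2R,5R)-1-[(2Z,6E,10Z)-2-(methoxycarbonyl)-6,10-dimethyl-12-{[(2E)-3-methylpent-2-enoyl]oxy}dodeca-2,6,10-trien-1-yl]-2,5-dimethylthiolan-1-ium bromide | CC/C(C)=C/C(=O)OC/C=C(/C)CC/C=C(\C)CC/C=C(/C(=O)OC)C[S+]1[C@H](C)CC[C@H]1C.[Br-]
F3 | step 8 | tert-butyl (6E,10Z)-3-hydroxy-6,10-dimethyl-2-methylidene-12-{[(2E)-3-methylpent-2-enoyl]oxy}dodeca-6,10-dienoate | CC/C(C)=C/C(=O)OC/C=C(/C)CC/C=C(\C)CCC(O)C(=C)C(=O)OC(C)(C)C
F4 | step 8 | tert-butyl (6E,10Z)-3-[(tert-butoxycarbonyl)oxy]-6,10-dimethyl-2-methylidene-12-{[(2E)-3-methylpent-2-enoyl]oxy}dodeca-6,10-dienoate | CC/C(C)=C/C(=O)OC/C=C(/C)CC/C=C(\C)CCC(OC(=O)OC(C)(C)C)C(=C)C(=O)OC(C)(C)C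
F5 | step 8 | tert-butyl (2E,6E,10Z)-6,10-dimethyl-12-{[(2E)-3-methylpent-2-enoyl]oxy}-2-[(2S,3S)-3-(2-methylprop-1-en-1-yl)oxiran-2-yl]dodeca-2,6,10-trienoate | CC/C(C)=C/C(=O)OC/C=C(/C)CC/C=C(\C)CC/C=C(/C(=O)OC(C)(C)C)[C@@H]1O[C@H]1C=C(C)C
F6 | step 4 | (2Z,6E,9E)-10-ethoxy-3,7-dimethyldeca-2,6,9-trien-1-yl (2E)-3-methylpent-2-enoate | CC/C(C)=C/C(=O)OC/C=C(/C)CC/C=C(\C)C/C=C/OCC
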